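**Retrosynthetic overview**

1. Last C–C bond: C1–C1′, by Mukaiyama aldol of silyl enol ether 14 (fragment 1, rings A and B) with α-silyloxy aldehyde 23 (fragment 2, ring C). The C2 hydroxyl follows by 1,3-syn reduction, and both C–Br bonds by inversion of secondary alcohols.
2. Ring A (C3a–C4–C5–C6–C7–C7a) is closed onto ring B in the key step: SmI2 joins C4 (the aldehyde carbon of 6) to C5, and C7a (the ring ketone of 6) to C7, of methyl vinyl ketone.
3. Enabling feature: C4 and C7a both flank the quaternary C3a and both can carry oxygen, so ring B can be a 2-formylcyclopentanone (a 1,3-dicarbonyl). C5–C6–C7(CH3)–OH is a reduced methyl vinyl ketone. The C7a oxygen sits β to the masked C2 ketone and later leaves as water to give the C1=C7a enone.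
4. C3a is the only stereocentre of fragment 1 set by a chiral catalyst; C7, C4, C7a, C1, C1′ and C2 are relayed from it. Ring order: B (bought) → A (step 6); ring C is made separately (steps 11–13) and joined last.

Key step: step 6

Remark: the bicyclic core is numbered as in indane (C1–C3, C3a, C4–C7, C7a; primed locants in the spiro-ketals); ring A is the cyclohexane ring, ring B the cyclopentane ring, ring C the bromocyclohexanol ring, and C1′ is the acetoxy-bearing carbon.

**Fragment 1 (rings A and B)**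

Step 1
Reactants: 1 3-ethoxycyclopent-2-en-1-one
Product: 2 3-ethoxy-5-methylcyclopent-2-en-1-one (racemic)
Conditions: LiN(i-Pr)2, THF, −78 °C; MeI, −78 → 0 °C
Reagents that add atoms: iodomethane, CI
Why: Stork–Danheiser α′-alkylation of the kinetic enolate of a vinylogous ester; the stereocentre formed here is erased in step 2.

Step 2
Reactants: 2 3-ethoxy-5-methylcyclopent-2-en-1-one
Product: 3 [(4-ethoxy-2-methylcyclopenta-1,4-dien-1-yl)oxy]trimethylsilane
Conditions: LiN(i-Pr)2, THF, −78 °C; TMSCl; non-aqueous work-up, used at once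
Reagents that add atoms: chlorotrimethylsilane, C[Si](C)(C)Cl
Why: Kinetic α′-deprotonation and O-silylation give the 1-alkoxy-3-silyloxy diene (a silicon enolate) whose methyl-bearing terminus is the nucleophilic carbon.

Step 3
Reactants: 3 [(4-ethoxy-2-methylcyclopenta-1,4-dien-1-yl)oxy]trimethylsilane
Product: 4 (5R)-3-ethoxy-5-(hydroxymethyl)-5-methylcyclopent-2-en-1-one
Conditions: aq. HCHO, Sc(OTf)3 (10 mol %), chiral 6,6′-bis(1-hydroxy-2,2-dimethylpropyl)-2,2′-bipyridine (12 mol %), DME–H2O, −20 °C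
Reagents that add atoms: formaldehyde, C=O
Why: Catalytic enantioselective hydroxymethylation of a silicon enolate (Mukaiyama aldol with aqueous formaldehyde under a chiral scandium–bipyridine complex) creates the quaternary C3a, the ligand enantiomer being the one that shields the face leading to the (S)-alcohol.

Step 4
Reactants: 4 (5R)-3-ethoxy-5-(hydroxymethyl)-5-methylcyclopent-2-en-1-one
Product: 5 (7R)-7-(hydroxymethyl)-7-methyl-1,4-dioxaspiro[4.4]nonan-8-one
Conditions: HOCH2CH2OH (5 equiv), TsOH·H2O (5 mol %), benzene, reflux, Dean–Stark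
Reagents that add atoms: ethane-1,2-diol, OCCO
Why: Acid-catalysed acetal exchange in which the glycol displaces ethanol from the vinylogous ester and closes by intramolecular oxa-Michael addition to the spiro-dioxolane of the 1,3-diketone, driven by removal of ethanol; the quaternary centre is not touched.

Step 5
Reactants: 5 (7R)-7-(hydroxymethyl)-7-methyl-1,4-dioxaspiro[4.4]nonan-8-one
Product: 6 (7R)-7-methyl-8-oxo-1,4-dioxaspiro[4.4]nonane-7-carbaldehyde
Conditions: Pr4N[RuO4] (5 mol %), NMO, 4 Å MS, CH2Cl2, rt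
Reagents that add atoms: none
Why: Ley–Griffith oxidation of the neopentyl primary alcohol under neutral conditions, which spares the base-sensitive β-keto ketal and gives a non-enolisable aldehyde.

Step 6
Reactants: 6 (7R)-7-methyl-8-oxo-1,4-dioxaspiro[4.4]nonane-7-carbaldehyde; 7 but-3-en-2-one
Product: 9 (3a′R,7′R,7a′S)-3a′,7′-dimethyloctahydrospiro[[1,3]dioxolane-2,2′-indene]-4′,7′,7a′-triol (C4′ epimers), via hydroxy diketone 8 (not isolated)
Conditions: SmI2 (4.5 equiv), t-BuOH (4 equiv), HMPA (8 equiv), THF, −78 °C, 6 and 7 (1.2 equiv) added slowly; then rt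
Reagents that add atoms: none
Why: Proposed new method: SmI2 reduces the chelated aldehyde of 6 to a ketyl that adds to the terminal carbon of methyl vinyl ketone (bond C4–C5), t-BuOH protonates the samarium enolate to hydroxy diketone 8, and two further electrons join the new methyl ketone and the ring ketone in a pinacol coupling (bond C7–C7a). The closest known reaction types are the intermolecular SmI2 ketyl–olefin coupling of aldehydes with acrylates or acrylonitrile and the intramolecular SmI2 pinacol cyclisation of 1,6-diketones; an enone as the olefin partner and the merger of both events in one flask are the untested parts. Ring A closes in the pinacol event by 6-exo-trig attack of the C7 ketyl on the C7a carbonyl, which for a six-membered ring fused to the cyclopentanone can only occur on the face that carries the C4 tether, so the C7a hydroxyl ends cis to the C3a methyl group. C7 is set by the trivalent samarium bridge between the two oxygens, which gives the cis-diol and hence the C7 hydroxyl cis to the C3a methyl group as in the target; C4 forms without control and is corrected in steps 7 and 8. The step needs chemoselectivity (aldehyde before ketones, cross-coupling before self-coupling of 7 or three-ring pinacol closure within 6), which the faster reduction of the chelated aldehyde and the slow addition are meant to secure.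

Step 7
Reactants: 9 (3a′R,7′R,7a′S)-3a′,7′-dimethyloctahydrospiro[[1,3]dioxolane-2,2′-indene]-4′,7′,7a′-triol (C4′ epimers)
Product: 10 (3a′S,7′R,7a′S)-7′,7a′-dihydroxy-3a′,7′-dimethyloctahydrospiro[[1,3]dioxolane-2,2′-inden]-4′-one
Conditions: Pr4N[RuO4] (5 mol %), NMO, 4 Å MS, CH2Cl2, 0 °C → rt
Reagents that add atoms: none
Why: Ley–Griffith oxidation of the only secondary alcohol merges both C4′ epimers into one ketone, the two tertiary alcohols being inert.

Step 8
Reactants: 10 (3a′S,7′R,7a′S)-7′,7a′-dihydroxy-3a′,7′-dimethyloctahydrospiro[[1,3]dioxolane-2,2′-inden]-4′-one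
Product: 12 (3aS,4R,7R)-4,7-dihydroxy-3a,7-dimethyl-3,3a,4,5,6,7-hexahydro-2H-inden-2-one, via axial alcohol 11 (not isolated)
Conditions: LiBH(s-Bu)3 (3.5 equiv), THF, −78 °C; then 1 M HCl, THF, 40 °C
Reagents that add atoms: water, O
Why: The bulky trialkylborohydride attacks the C4′ ketone from the equatorial side (the axial side is screened by the syn-axial C1′ methylene of the cis-fused system) to give the axial alcohol trans to the C3a′ methyl group, and aqueous acid then hydrolyses the dioxolane and dehydrates the tertiary β-hydroxy ketone (acid-catalysed aldol dehydration) to the enone.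

Step 9
Reactants: 12 (3aS,4R,7R)-4,7-dihydroxy-3a,7-dimethyl-3,3a,4,5,6,7-hexahydro-2H-inden-2-one
Product: 13 (3aS,4S,7R)-4-bromo-7-hydroxy-3a,7-dimethyl-3,3a,4,5,6,7-hexahydro-2H-inden-2-one
Conditions: CBr4, PPh3, 2,6-lutidine, CH2Cl2, 0 °C → rt
Reagents that add atoms: tetrabromomethane, BrC(Br)(Br)Br
Why: Appel reaction, in which bromide displaces the oxyphosphonium group of the axial alcohol by SN2 with inversion to give the equatorial (4S) bromide cis to the C3a methyl group, while the hindered tertiary alcohol should not react.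

Step 10
Reactants: 13 (3aS,4S,7R)-4-bromo-7-hydroxy-3a,7-dimethyl-3,3a,4,5,6,7-hexahydro-2H-inden-2-one
Product: 14 (3aS,4S,7R,7aS)-4-bromo-3a,7-dimethyl-2-[(trimethylsilyl)oxy]-3a,4,5,6,7,7a-hexahydro-3H-inden-7-ol
Conditions: [(Ph3P)CuH]6 (0.5 equiv), TMSCl (3 equiv), THF, −40 → 0 °C
Reagents that add atoms: chlorotrimethylsilane, C[Si](C)(C)Cl
Why: Copper hydride conjugate reduction (Stryker's reagent) with silyl trapping, in which hydride reaches C7a from the face opposite the axial C3a methyl and C7 hydroxyl groups, setting the trans ring fusion and giving the regiodefined C1=C2 silyl enol ether.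

**Fragment 2 (ring C)**

Step 11
Reactants: 15 6-methylhept-5-en-2-one
Product: 16 4-[(2R)-3,3-dimethyloxiran-2-yl]butan-2-one
Conditions: D-fructose-derived Shi ketone (30 mol %), Oxone (2KHSO5·KHSO4·K2SO4), K2CO3, Bu4NHSO4, MeCN–CH2(OMe)2–aq. Na2B4O7, 0 °C
Reagents that add atoms: potassium peroxymonosulfate, [K+].[O-]S(=O)(=O)OO
Why: Shi asymmetric epoxidation (chiral dioxirane, spiro transition state) of the trisubstituted alkene sets the future bromine-bearing carbon as the (R)-epoxide.

Step 12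
Reactants: 16 4-[(2R)-3,3-dimethyloxiran-2-yl]butan-2-one
Product: 17 ({4-[(2R)-3,3-dimethyloxiran-2-yl]but-1-en-2-yl}oxy)trimethylsilane
Conditions: LiN(i-Pr)2, THF, −78 °C; TMSCl
Reagents that add atoms: chlorotrimethylsilane, C[Si](C)(C)Cl
Why: Kinetic deprotonation of the methyl ketone at the methyl group followed by O-silylation, the epoxide being inert to the hindered amide base at −78 °C.

Step 13
Reactants: 17 ({4-[(2R)-3,3-dimethyloxiran-2-yl]but-1-en-2-yl}oxy)trimethylsilane
Product: 19 (4R)-4-hydroxy-3,3-dimethylcyclohexan-1-one, via silyl ether 18 (not isolated)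
Conditions: TMSOTf (10 mol %), CH2Cl2, −78 °C; then 1 M HCl, THF, 0 °C
Reagents that add atoms: none
Why: Epoxide-initiated cation–olefin cyclisation terminated by a silyl enol ether: the Lewis acid opens the epoxide at its tertiary carbon, the enol ether carbon closes the six-membered ring, and silyl transfer to the alkoxide turns the catalyst over, with the C–O bond of the stereocentre left intact so that the (R) configuration is kept.

Step 14
Reactants: 19 (4R)-4-hydroxy-3,3-dimethylcyclohexan-1-one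
Product: 20 (4S)-4-bromo-3,3-dimethylcyclohexan-1-one
Conditions: CBr4, PPh3, CH2Cl2, 0 °C → rt
Reagents that add atoms: tetrabromomethane, BrC(Br)(Br)Br
Why: Appel reaction with SN2 inversion at the carbinol carbon gives the (S)-bromide.

Step 15
Reactants: 20 (4S)-4-bromo-3,3-dimethylcyclohexan-1-one
Product: 21 (1R,4S)-4-bromo-1-ethenyl-3,3-dimethylcyclohexan-1-ol
Conditions: CH2=CHMgBr, CeCl3, THF, −78 °C
Reagents that add atoms: vinylmagnesium bromide, C=C[Mg]Br
Why: Organocerium 1,2-addition (non-basic, so neither enolisation nor cyclopropane formation from the γ-bromo ketone) from the equatorial side, away from the axial C3 methyl group, on the chair with equatorial bromine puts the vinyl group trans to bromine and the hydroxyl axial; the epimer arising from the chair with axial bromine is expected as a minor product and is removed by chromatography.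

Step 16
Reactants: 21 (1R,4S)-4-bromo-1-ethenyl-3,3-dimethylcyclohexan-1-ol
Product: 22 {[(1R,4S)-4-bromo-1-ethenyl-3,3-dimethylcyclohexyl]oxy}triethylsilane
Conditions: TESOTf, 2,6-lutidine, CH2Cl2, −78 → 0 °C
Reagents that add atoms: triethylsilyl trifluoromethanesulfonate, CC[Si](CC)(CC)OS(=O)(=O)C(F)(F)F
Why: Silylation of the hindered tertiary alcohol with a silyl triflate and a non-nucleophilic base.

Step 17
Reactants: 22 {[(1R,4S)-4-bromo-1-ethenyl-3,3-dimethylcyclohexyl]oxy}triethylsilane
Product: 23 (1R,4S)-4-bromo-3,3-dimethyl-1-[(triethylsilyl)oxy]cyclohexane-1-carbaldehyde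
Conditions: O3, CH2Cl2–MeOH, −78 °C; Me2S
Reagents that add atoms: ozone, [O-][O+]=O
Why: Ozonolysis of the vinyl group with reductive work-up gives the non-enolisable α-silyloxy aldehyde.

**Coupling and end game**

Step 18
Reactants: 14 (3aS,4S,7R,7aS)-4-bromo-3a,7-dimethyl-2-[(trimethylsilyl)oxy]-3a,4,5,6,7,7a-hexahydro-3H-inden-7-ol; 23 (1R,4S)-4-bromo-3,3-dimethyl-1-[(triethylsilyl)oxy]cyclohexane-1-carbaldehyde
Product: 24 (1R,3aS,4S,7R,7aS)-4-bromo-1-[(R)-{(1R,4S)-4-bromo-3,3-dimethyl-1-[(triethylsilyl)oxy]cyclohexyl}(hydroxy)methyl]-7-hydroxy-3a,7-dimethyloctahydro-2H-inden-2-one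
Conditions: BF3·OEt2 (1.2 equiv), CH2Cl2, −78 °C; aq. NaHCO3
Reagents that add atoms: none
Why: Mukaiyama aldol through an open transition state: the aldehyde reaches C1 from the face opposite C7 on the adjacent C7a and opposite the C3a methyl group (C1 substituent trans to the ring A bond), and the antiperiplanar arrangement that turns the bulky cyclohexyl group away from ring B gives the syn relationship, that is (R) at C1′.

Step 19
Reactants: 24 (1R,3aS,4S,7R,7aS)-4-bromo-1-[(R)-{(1R,4S)-4-bromo-3,3-dimethyl-1-[(triethylsilyl)oxy]cyclohexyl}(hydroxy)methyl]-7-hydroxy-3a,7-dimethyloctahydro-2H-inden-2-one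
Product: 25 (1S,2R,3aS,4S,7R,7aS)-4-bromo-1-[(R)-{(1R,4S)-4-bromo-3,3-dimethyl-1-[(triethylsilyl)oxy]cyclohexyl}(hydroxy)methyl]-3a,7-dimethyloctahydro-1H-indene-2,7-diol
Conditions: Et2BOMe, THF–MeOH (4:1), −78 °C; NaBH4; AcOH, then MeOH co-evaporation
Reagents that add atoms: none
Why: Narasaka–Prasad reduction, in which boron ties the C1′ oxygen to the ketone oxygen and external hydride attacks the ketone on the face opposite this chelate ring, giving the 1,3-syn diol with the C2 hydroxyl cis to the side chain.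

Step 20
Reactants: 25 (1S,2R,3aS,4S,7R,7aS)-4-bromo-1-[(R)-{(1R,4S)-4-bromo-3,3-dimethyl-1-[(triethylsilyl)oxy]cyclohexyl}(hydroxy)methyl]-3a,7-dimethyloctahydro-1H-indene-2,7-diol
Product: 26 (1R,2R,3aS,4S,7R,7aS)-4-bromo-1-[(R)-{(1R,4S)-4-bromo-3,3-dimethyl-1-[(triethylsilyl)oxy]cyclohexyl}(hydroxy)methyl]-3a,7-dimethyl-2-[(triethylsilyl)oxy]octahydro-1H-inden-7-ol
Conditions: TESCl (1.1 equiv), imidazole, CH2Cl2, −20 °C
Reagents that add atoms: chlorotriethylsilane, CC[Si](Cl)(CC)CC
Why: Silylation selective for the ring secondary alcohol, which is less hindered than the C1′ hydroxyl (flanked by a quaternary carbon) and than the tertiary alcohol.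

Step 21
Reactants: 26 (1R,2R,3aS,4S,7R,7aS)-4-bromo-1-[(R)-{(1R,4S)-4-bromo-3,3-dimethyl-1-[(triethylsilyl)oxy]cyclohexyl}(hydroxy)methyl]-3a,7-dimethyl-2-[(triethylsilyl)oxy]octahydro-1H-inden-7-ol
Product: 27 (R)-[(1R,2R,3aS,4S,7R,7aS)-4-bromo-7-hydroxy-3a,7-dimethyl-2-[(triethylsilyl)oxy]octahydro-1H-inden-1-yl]{(1R,4S)-4-bromo-3,3-dimethyl-1-[(triethylsilyl)oxy]cyclohexyl}methyl acetate
Conditions: Ac2O, DMAP, Et3N, CH2Cl2, rt → 40 °C
Reagents that add atoms: acetic anhydride, CC(=O)OC(C)=O
Why: DMAP-catalysed acylation of the only remaining secondary alcohol, the axial tertiary alcohol being too hindered to react.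

Step 22
Reactants: 27 (R)-[(1R,2R,3aS,4S,7R,7aS)-4-bromo-7-hydroxy-3a,7-dimethyl-2-[(triethylsilyl)oxy]octahydro-1H-inden-1-yl]{(1R,4S)-4-bromo-3,3-dimethyl-1-[(triethylsilyl)oxy]cyclohexyl}methyl acetate
Product: 28 (R)-[(1S,2R,3aS,4S,7R,7aS)-4-bromo-2,7-dihydroxy-3a,7-dimethyloctahydro-1H-inden-1-yl][(1R,4S)-4-bromo-1-hydroxy-3,3-dimethylcyclohexyl]methyl acetate (CNP0166243.1)
Conditions: HF·pyridine, pyridine, THF, 0 °C → rt
Reagents that add atoms: none
Why: Fluoride cleavage of both triethylsilyl ethers under buffered acidic conditions, under which the acetate should neither migrate nor hydrolyse.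

**Compound list**

1 | 3-ethoxycyclopent-2-en-1-one | CCOC1=CC(=O)CC1 | starting material
2 | 3-ethoxy-5-methylcyclopent-2-en-1-one (racemic) | CCOC1=CC(=O)C(C)C1 | intermediate
3 | [(4-ethoxy-2-methylcyclopenta-1,4-dien-1-yl)oxy]trimethylsilane | CCOC1=CC(O[Si](C)(C)C)=C(C)C1 | intermediate
4 | (5R)-3-ethoxy-5-(hydroxymethyl)-5-methylcyclopent-2-en-1-one | CCOC1=CC(=O)[C@@](C)(CO)C1 | intermediate
5 | (7R)-7-(hydroxymethyl)-7-methyl-1,4-dioxaspiro[4.4]nonan-8-one | OC[C@@]1(C)CC2(OCCO2)CC1=O | intermediate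
6 | (7R)-7-methyl-8-oxo-1,4-dioxaspiro[4.4]nonane-7-carbaldehyde | O=C[C@@]1(C)CC2(OCCO2)CC1=O | intermediate
7 | but-3-en-2-one (methyl vinyl ketone) | CC(=O)C=C | starting material
8 | (7R)-7-(1-hydroxy-4-oxopentyl)-7-methyl-1,4-dioxaspiro[4.4]nonan-8-one (both carbinol epimers; formed as its samarium alkoxide) | CC(=O)CCC(O)[C@@]1(C)CC2(OCCO2)CC1=O | intermediate
9 | (3a′R,7′R,7a′S)-3a′,7′-dimethyloctahydrospiro[[1,3]dioxolane-2,2′-indene]-4′,7′,7a′-triol (C4′ epimers; 7′-OH, 7a′-OH and 3a′-CH3 all cis) | C1C3(OCCO3)C[C@]2(C)C(O)CC[C@@](C)(O)[C@]12O | intermediate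
10 | (3a′S,7′R,7a′S)-7′,7a′-dihydroxy-3a′,7′-dimethyloctahydrospiro[[1,3]dioxolane-2,2′-inden]-4′-one | C1C3(OCCO3)C[C@]2(C)C(=O)CC[C@@](C)(O)[C@]12O | intermediate
11 | (3a′R,4′R,7′R,7a′S)-3a′,7′-dimethyloctahydrospiro[[1,3]dioxolane-2,2′-indene]-4′,7′,7a′-triol (4′-OH axial, trans to 3a′-CH3) | C1C3(OCCO3)C[C@]2(C)[C@H](O)CC[C@@](C)(O)[C@]12O | intermediate
12 | (3aS,4R,7R)-4,7-dihydroxy-3a,7-dimethyl-3,3a,4,5,6,7-hexahydro-2H-inden-2-one | O=C1C[C@]2(C)[C@H](O)CC[C@@](C)(O)C2=C1 | intermediate
13 | (3aS,4S,7R)-4-bromo-7-hydroxy-3a,7-dimethyl-3,3a,4,5,6,7-hexahydro-2H-inden-2-one | O=C1C[C@]2(C)[C@@H](Br)CC[C@@](C)(O)C2=C1 | intermediate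
14 | (3aS,4S,7R,7aS)-4-bromo-3a,7-dimethyl-2-[(trimethylsilyl)oxy]-3a,4,5,6,7,7a-hexahydro-3H-inden-7-ol (trans ring fusion) | C1=C(O[Si](C)(C)C)C[C@]2(C)[C@@H](Br)CC[C@@](C)(O)[C@@H]12 | intermediate
15 | 6-methylhept-5-en-2-one | CC(=O)CCC=C(C)C | starting material
16 | 4-[(2R)-3,3-dimethyloxiran-2-yl]butan-2-one | CC(=O)CC[C@H]1OC1(C)C | intermediate
17 | ({4-[(2R)-3,3-dimethyloxiran-2-yl]but-1-en-2-yl}oxy)trimethylsilane | C=C(O[Si](C)(C)C)CC[C@H]1OC1(C)C | intermediate
18 | (4R)-3,3-dimethyl-4-[(trimethylsilyl)oxy]cyclohexan-1-one | O=C1CC[C@@H](O[Si](C)(C)C)C(C)(C)C1 | intermediate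
19 | (4R)-4-hydroxy-3,3-dimethylcyclohexan-1-one | O=C1CC[C@@H](O)C(C)(C)C1 | intermediate
20 | (4S)-4-bromo-3,3-dimethylcyclohexan-1-one | O=C1CC[C@H](Br)C(C)(C)C1 | intermediate
21 | (1R,4S)-4-bromo-1-ethenyl-3,3-dimethylcyclohexan-1-ol | C=C[C@@]1(O)CC[C@H](Br)C(C)(C)C1 | intermediate
22 | {[(1R,4S)-4-bromo-1-ethenyl-3,3-dimethylcyclohexyl]oxy}triethylsilane | C=C[C@@]1(O[Si](CC)(CC)CC)CC[C@H](Br)C(C)(C)C1 | intermediate
23 | (1R,4S)-4-bromo-3,3-dimethyl-1-[(triethylsilyl)oxy]cyclohexane-1-carbaldehyde | O=C[C@@]1(O[Si](CC)(CC)CC)CC[C@H](Br)C(C)(C)C1 | intermediate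
24 | (1R,3aS,4S,7R,7aS)-4-bromo-1-[(R)-{(1R,4S)-4-bromo-3,3-dimethyl-1-[(triethylsilyl)oxy]cyclohexyl}(hydroxy)methyl]-7-hydroxy-3a,7-dimethyloctahydro-2H-inden-2-one | O[C@H]([C@@H]1C(=O)C[C@]2(C)[C@@H](Br)CC[C@@](C)(O)[C@@H]12)[C@@]1(O[Si](CC)(CC)CC)CC[C@H](Br)C(C)(C)C1 | intermediate
25 | (1S,2R,3aS,4S,7R,7aS)-4-bromo-1-[(R)-{(1R,4S)-4-bromo-3,3-dimethyl-1-[(triethylsilyl)oxy]cyclohexyl}(hydroxy)methyl]-3a,7-dimethyloctahydro-1H-indene-2,7-diol | O[C@H]([C@@H]1[C@H](O)C[C@]2(C)[C@@H](Br)CC[C@@](C)(O)[C@@H]12)[C@@]1(O[Si](CC)(CC)CC)CC[C@H](Br)C(C)(C)C1 | intermediate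
26 | (1R,2R,3aS,4S,7R,7aS)-4-bromo-1-[(R)-{(1R,4S)-4-bromo-3,3-dimethyl-1-[(triethylsilyl)oxy]cyclohexyl}(hydroxy)methyl]-3a,7-dimethyl-2-[(triethylsilyl)oxy]octahydro-1H-inden-7-ol | O[C@H]([C@@H]1[C@H](O[Si](CC)(CC)CC)C[C@]2(C)[C@@H](Br)CC[C@@](C)(O)[C@@H]12)[C@@]1(O[Si](CC)(CC)CC)CC[C@H](Br)C(C)(C)C1 | intermediate
27 | (R)-[(1R,2R,3aS,4S,7R,7aS)-4-bromo-7-hydroxy-3a,7-dimethyl-2-[(triethylsilyl)oxy]octahydro-1H-inden-1-yl]{(1R,4S)-4-bromo-3,3-dimethyl-1-[(triethylsilyl)oxy]cyclohexyl}methyl acetate | CC(=O)O[C@H]([C@@H]1[C@H](O[Si](CC)(CC)CC)C[C@]2(C)[C@@H](Br)CC[C@@](C)(O)[C@@H]12)[C@@]1(O[Si](CC)(CC)CC)CC[C@H](Br)C(C)(C)C1 | intermediate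
28 | (R)-[(1S,2R,3aS,4S,7R,7aS)-4-bromo-2,7-dihydroxy-3a,7-dimethyloctahydro-1H-inden-1-yl][(1R,4S)-4-bromo-1-hydroxy-3,3-dimethylcyclohexyl]methyl acetate | CC(=O)O[C@H]([C@@H]1[C@H](O)C[C@]2(C)[C@@H](Br)CC[C@@](C)(O)[C@@H]12)[C@@]1(O)CC[C@H](Br)C(C)(C)C1 | target

**Step count and risks**

Total step count: 22. Longest linear sequence: 15 steps (steps 1–10 and 18–22, from 1).

Steps most likely to fail:

1. Step 6 (Proposed new method). Reduction and self-coupling of the enone, or closure of the aldehyde ketyl onto the neighbouring ring ketone, may outrun the cross-coupling. The fallback uses known chemistry and sets out from 6: but-3-enylmagnesium bromide with CeCl3 in THF at −78 °C adds to the aldehyde and gives the pentenyl carbinol F1. Wacker oxidation (PdCl2, CuCl, O2, DMF–H2O) then turns the terminal alkene into the methyl ketone 8, now isolated. SmI2 with HMPA and t-BuOH effects the known intramolecular pinacol cyclisation of this 1,6-diketone, and the route is rejoined at 9.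

2. Step 9. Ionisation, elimination or a 1,2-shift at the neopentylic oxyphosphonium centre may outrun backside attack by bromide. The fallback makes the C–Br bond on an sp2 carbon instead and sets out from 10: hydrazine hydrate gives the hydrazone F2, and Barton-type bromination (N-bromosuccinimide, pyridine) gives the vinyl bromide F3. Diimide (potassium azodicarboxylate, AcOH) adds hydrogen from the face opposite the axial C3a′ methyl and C7′ hydroxyl groups without cleaving the C–Br bond and gives the equatorial bromide F4. 1 M HCl then removes the ketal and dehydrates, and the route is rejoined at 13.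

3. Step 14. Elimination or rearrangement next to the quaternary carbon may again outrun substitution. The fallback forms the C–Br bond at the alkene stage and sets out from 15: LiN(i-Pr)2 and TMSCl give the dienyl silyl ether F5. An enantioselective bromonium-induced cyclisation (N-bromosuccinimide, chiral phosphoramidite Lewis base, toluene, −40 °C) then adds bromine and the ring C–C bond anti across the trisubstituted alkene, and the route is rejoined at 20.

**Further compounds**

F1 | step 6 | (7R)-7-(1-hydroxypent-4-en-1-yl)-7-methyl-1,4-dioxaspiro[4.4]nonan-8-one (carbinol epimers) | C=CCCC(O)[C@@]1(C)CC2(OCCO2)CC1=O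
F2 | step 9 | hydrazone of 10 at C4′ | C1C3(OCCO3)C[C@]2(C)C(=NN)CC[C@@](C)(O)[C@]12O
F3 | step 9 | 4′-bromo-4′,5′-alkene derived from 10 (vinyl bromide, ketal and cis-diol kept) | C1C3(OCCO3)C[C@]2(C)C(Br)=CC[C@@](C)(O)[C@]12O
F4 | step 9 | (3a′S,4′S,7′R,7a′S)-4′-bromo-3a′,7′-dimethyloctahydrospiro[[1,3]dioxolane-2,2′-indene]-7′,7a′-diol | C1C3(OCCO3)C[C@]2(C)[C@@H](Br)CC[C@@](C)(O)[C@]12O
F5 | step 14 | trimethyl[(6-methylhepta-1,5-dien-2-yl)oxy]silane | C=C(O[Si](C)(C)C)CCC=C(C)C
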